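**Strategy.** The route rests on cutting ring B (the cyclopentane) at two bonds: C3–isopropenyl and C2–CH2 (the bridge to ring A), with C1 the later carbinol carbon. These three contiguous ring-B atoms map onto the β-carbon, α-carbon and carbonyl carbon of cyclopent-2-enone. In one flask a copper/phosphoramidite-catalysed conjugate addition of an isopropenylalane sets C3, and the regiodefined enolate is benzylated at C2, trans to isopropenyl. The electrophile is a hexasubstituted benzyl bromide: a MOM-protected methylphloroglucinol core carrying a ring bromine that slows ionisation, blocks self-alkylation and is later exchanged for the isobutyryl group. Methyl addition, acylation, MOM removal and catalyst-controlled dearomative prenylation of ring A finish the target.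

Key step: step 7

Assumption: ring A is treated as the drawn 3,5-dihydroxycyclohexa-2,4-dien-1-one tautomer; its enol tautomers interconvert without touching the quaternary carbon (6R in this drawing).

**Step 1**
Reactants: 1 2-methylbenzene-1,3,5-triol (methylphloroglucinol)
Product: 3 2,4,6-trihydroxy-3-methylbenzaldehyde, via aryl iminium chloride 2 (not isolated)
Conditions: POCl3, DMF, EtOAc, 0 °C → rt; then H2O, 60 °C
Reagents that add atoms: N,N-dimethylformamide, CN(C)C=O; water, O
Why: Vilsmeier–Haack formylation attacks one of the two equivalent free positions of the electron-rich ring and stops after one substitution because the iminium group deactivates the arene, and hydrolysis then frees the aldehyde.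

**Step 2**
Reactants: 3 2,4,6-trihydroxy-3-methylbenzaldehyde
Product: 4 2,4,6-tris(methoxymethoxy)-3-methylbenzaldehyde
Conditions: NaH, MOMCl, DMF, 0 °C → rt
Reagents that add atoms: chloromethyl methyl ether, COCCl
Why: Williamson O-alkylation of the three phenoxides by the hard electrophile MOMCl, with full deprotonation by NaH in DMF overcoming the hydrogen bond between the ortho hydroxyls and the aldehyde.

**Step 3**
Reactants: 4 2,4,6-tris(methoxymethoxy)-3-methylbenzaldehyde
Product: 5 3-bromo-2,4,6-tris(methoxymethoxy)-5-methylbenzaldehyde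
Conditions: NBS, MeCN, 0 °C → rt, dark
Reagents that add atoms: N-bromosuccinimide, O=C1CCC(=O)N1Br
Why: Electrophilic aromatic bromination at the only free ring position, which is activated by two ortho and one para acetal oxygen and lies meta to the aldehyde.

**Step 4**
Reactants: 5 3-bromo-2,4,6-tris(methoxymethoxy)-5-methylbenzaldehyde
Product: 6 [3-bromo-2,4,6-tris(methoxymethoxy)-5-methylphenyl]methanol
Conditions: NaBH4, THF/MeOH, 0 °C
Reagents that add atoms: none
Why: Borohydride reduction of the aldehyde, to which the aryl bromide and the MOM acetals are inert.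

**Step 5**
Reactants: 6 [3-bromo-2,4,6-tris(methoxymethoxy)-5-methylphenyl]methanol
Product: 8 3-bromo-2,4,6-tris(methoxymethoxy)-5-methylbenzyl bromide, via alkoxyphosphonium bromide 7 (not isolated)
Conditions: CBr4, PPh3, CH2Cl2, −20 → 0 °C; cold filtration through basic alumina; used at once
Reagents that add atoms: carbon tetrabromide, BrC(Br)(Br)Br
Why: The Appel reaction replaces the benzylic hydroxyl under neutral conditions that spare the MOM groups, while the ring bromine meta to the new CH2Br slows ionisation and leaves no free ring position for self-alkylation, so the bromide should last until it is used.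

**Step 6**
Reactants: 9 2-bromopropene
Product: 11 dimethyl(prop-1-en-2-yl)aluminium (ether/hexane solution), via isopropenyllithium 10 (not isolated)
Conditions: t-BuLi (2 equiv), Et2O, −78 °C; then Me2AlCl (hexanes), −78 °C → rt; supernatant used
Reagents that add atoms: dimethylaluminium chloride, C[Al](C)Cl
Why: Bromine–lithium exchange (the second equivalent of t-BuLi destroys the tert-butyl bromide formed) followed by salt metathesis with Me2AlCl gives the mixed alane, whose sp2 group is the one passed on to copper.

**Step 7**
Reactants: 12 cyclopent-2-en-1-one; 11 dimethyl(prop-1-en-2-yl)aluminium; 8 3-bromo-2,4,6-tris(methoxymethoxy)-5-methylbenzyl bromide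
Product: 15 (2S,3R)-2-{[3-bromo-2,4,6-tris(methoxymethoxy)-5-methylphenyl]methyl}-3-(prop-1-en-2-yl)cyclopentan-1-one, via aluminium enolate 13 (not isolated), via lithium aluminate enolate 14 (not isolated)
Conditions: Cu(OTf)2 (5 mol %), O,O'-(1,1'-binaphthalene-2,2'-diyl)-N,N-bis(1-phenylethyl)phosphoramidite (10 mol %, the diastereomer whose binaphthyl axis has the opposite CIP descriptor to both phenylethyl centres, as the enantiomer that gives 3R), Et2O, −30 °C; then MeLi (1 equiv per Al), −78 °C; then 8 (limiting), THF/DMPU, −78 → −20 °C; aq. Rochelle salt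
Reagents that add atoms: none
Why: The alane reduces Cu(OTf)2 to a monovalent copper–phosphoramidite complex, which takes the isopropenyl group from aluminium and delivers it to the β-carbon of 12, leaving aluminium enolate 13 with its double bond fixed between C1 and C2. The closest known chemistry is the copper-catalysed asymmetric conjugate addition of alkenylalanes to cyclic enones with trapping of the enolate, together with the alkylation of aluminium enolates after conversion into lithium aluminates by MeLi. No ring is closed; only the C3–isopropenyl and C2–CH2 bonds are formed. C3 (R) is set by the chiral ligand on copper, whose hand is fixed in a trial run by protonating the enolate to the known 3-isopropenylcyclopentanone; C2 (S) is set by C3, because ate complex 14 is benzylated by SN2 on the face away from the isopropenyl group. The step needs enantioface selectivity at the β-carbon (ligand), alkylation at C2 and not C5 (the enolate is formed regiospecifically and is alkylated cold by a very reactive benzylic bromide before proton transfer can scramble it), and no copper-mediated coupling of the alane with 8 (8 is added only after 12 is consumed and MeLi has tied up aluminium as the aluminate).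

**Step 8**
Reactants: 15 (2S,3R)-2-{[3-bromo-2,4,6-tris(methoxymethoxy)-5-methylphenyl]methyl}-3-(prop-1-en-2-yl)cyclopentan-1-one
Product: 16 (1R,2S,3R)-2-{[3-bromo-2,4,6-tris(methoxymethoxy)-5-methylphenyl]methyl}-1-methyl-3-(prop-1-en-2-yl)cyclopentan-1-ol
Conditions: CeCl3 (anhydrous), MeLi, THF, −78 °C; aq. NH4Cl
Reagents that add atoms: methyllithium, [Li]C
Why: Organocerium 1,2-addition is non-basic, so C2 is not enolised, and methyl should enter on the carbonyl face anti to the bulky adjacent arylmethyl group, which places the new hydroxyl cis to the bridge (1R).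

**Step 9**
Reactants: 16 (1R,2S,3R)-2-{[3-bromo-2,4,6-tris(methoxymethoxy)-5-methylphenyl]methyl}-1-methyl-3-(prop-1-en-2-yl)cyclopentan-1-ol; 17 N-methoxy-N,2-dimethylpropanamide
Product: 20 1-[3-{[(1S,2R,5R)-2-hydroxy-2-methyl-5-(prop-1-en-2-yl)cyclopentyl]methyl}-2,4,6-tris(methoxymethoxy)-5-methylphenyl]-2-methylpropan-1-one, via dilithio intermediate 18 (not isolated), via tetrahedral adduct 19 (not isolated)
Conditions: n-BuLi (2.1 equiv), THF, −78 °C; then 17, −78 → 0 °C; aq. NH4Cl
Reagents that add atoms: none
Why: After deprotonation of the tertiary alcohol, bromine–lithium exchange gives an aryllithium flanked by two coordinating MOM oxygens, which adds once to the Weinreb amide and releases the ketone only on work-up (Weinreb ketone synthesis).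

**Step 10**
Reactants: 20 1-[3-{[(1S,2R,5R)-2-hydroxy-2-methyl-5-(prop-1-en-2-yl)cyclopentyl]methyl}-2,4,6-tris(methoxymethoxy)-5-methylphenyl]-2-methylpropan-1-one
Product: 21 1-[2,4,6-trihydroxy-3-{[(1S,2R,5R)-2-hydroxy-2-methyl-5-(prop-1-en-2-yl)cyclopentyl]methyl}-5-methylphenyl]-2-methylpropan-1-one
Conditions: ZnBr2, n-PrSH, CH2Cl2, 0 °C, argon
Reagents that add atoms: none
Why: Zinc-activated transacetalisation with the thiol as soft nucleophile should cleave the three aryl MOM ethers quickly without protic acid, so the tertiary alcohol and the isopropenyl group are not expected to ionise.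

**Step 11**
Reactants: 21 1-[2,4,6-trihydroxy-3-{[(1S,2R,5R)-2-hydroxy-2-methyl-5-(prop-1-en-2-yl)cyclopentyl]methyl}-5-methylphenyl]-2-methylpropan-1-one; 22 3-methylbut-2-en-1-yl acetate (prenyl acetate)
Product: 23 (6R)-3,5-dihydroxy-4-{[(1S,2R,5R)-2-hydroxy-2-methyl-5-(prop-1-en-2-yl)cyclopentyl]methyl}-6-methyl-6-(3-methylbut-2-en-1-yl)-2-(2-methylpropanoyl)cyclohexa-2,4-dien-1-one (target)
Conditions: Pd2(dba)3·CHCl3 (2.5 mol %), N,N'-(trans-cyclohexane-1,2-diyl)bis[2-(diphenylphosphanyl)benzamide] (7.5 mol %, one antipode), Et3N (1.1 equiv), THF (degassed), 0 °C → rt; dilute aq. citric acid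
Reagents that add atoms: none
Why: Proposed new method: the triethylammonium phenoxide of 21 should attack the π-prenyl palladium complex formed from 22 by outer-sphere Tsuji–Trost attack at the unsubstituted allyl terminus, through the methyl-bearing ring carbon (C5 of the arene, C6 of 23), which is less hindered than the bridge-bearing carbon, while any O-prenyl ether is re-ionised by zerovalent palladium; the chiral pocket of the diphosphine (antipode fixed in the first run) is relied on to select the face giving 6R because the ring-B stereocentres are too remote to do so; the closest known reactions are the palladium-catalysed asymmetric allylic dearomatisation of naphthols and the non-asymmetric palladium-catalysed or base-mediated dearomative C-allylation of acylphloroglucinols.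

**Compound list**

1 | 2-methylbenzene-1,3,5-triol (methylphloroglucinol) | Cc1c(O)cc(O)cc1O | starting material
2 | N-[(2,4,6-trihydroxy-3-methylphenyl)methylidene]-N-methylmethanaminium chloride | Cc1c(O)cc(O)c(C=[N+](C)C)c1O.[Cl-] | intermediate
3 | 2,4,6-trihydroxy-3-methylbenzaldehyde | Cc1c(O)cc(O)c(C=O)c1O | intermediate
4 | 2,4,6-tris(methoxymethoxy)-3-methylbenzaldehyde | Cc1c(OCOC)cc(OCOC)c(C=O)c1OCOC | intermediate
5 | 3-bromo-2,4,6-tris(methoxymethoxy)-5-methylbenzaldehyde | Cc1c(OCOC)c(Br)c(OCOC)c(C=O)c1OCOC | intermediate
6 | [3-bromo-2,4,6-tris(methoxymethoxy)-5-methylphenyl]methanol | Cc1c(OCOC)c(Br)c(OCOC)c(CO)c1OCOC | intermediate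
7 | {[3-bromo-2,4,6-tris(methoxymethoxy)-5-methylphenyl]methoxy}triphenylphosphonium bromide | Cc1c(OCOC)c(Br)c(OCOC)c(CO[P+](c2ccccc2)(c2ccccc2)c2ccccc2)c1OCOC.[Br-] | intermediate
8 | 3-bromo-2,4,6-tris(methoxymethoxy)-5-methylbenzyl bromide | Cc1c(OCOC)c(Br)c(OCOC)c(CBr)c1OCOC | intermediate
9 | 2-bromopropene | C=C(C)Br | starting material
10 | prop-1-en-2-yllithium | C=C(C)[Li] | intermediate
11 | dimethyl(prop-1-en-2-yl)aluminium | C=C(C)[Al](C)C | intermediate
12 | cyclopent-2-en-1-one | O=C1C=CCC1 | starting material
13 | dimethyl{[(3R)-3-(prop-1-en-2-yl)cyclopent-1-en-1-yl]oxy}aluminium | C=C(C)[C@@H]1CCC(O[Al](C)C)=C1 | intermediate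
14 | lithium trimethyl{[(3R)-3-(prop-1-en-2-yl)cyclopent-1-en-1-yl]oxy}aluminate | C=C(C)[C@@H]1CCC(O[Al-](C)(C)C)=C1.[Li+] | intermediate
15 | (2S,3R)-2-{[3-bromo-2,4,6-tris(methoxymethoxy)-5-methylphenyl]methyl}-3-(prop-1-en-2-yl)cyclopentan-1-one | C=C(C)[C@@H]1CCC(=O)[C@H]1Cc1c(OCOC)c(C)c(OCOC)c(Br)c1OCOC | intermediate
16 | (1R,2S,3R)-2-{[3-bromo-2,4,6-tris(methoxymethoxy)-5-methylphenyl]methyl}-1-methyl-3-(prop-1-en-2-yl)cyclopentan-1-ol | C=C(C)[C@@H]1CC[C@@](C)(O)[C@H]1Cc1c(OCOC)c(C)c(OCOC)c(Br)c1OCOC | intermediate
17 | N-methoxy-N,2-dimethylpropanamide | CC(C)C(=O)N(C)OC | starting material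
18 | lithium (1R,2S,3R)-2-{[3-lithio-2,4,6-tris(methoxymethoxy)-5-methylphenyl]methyl}-1-methyl-3-(prop-1-en-2-yl)cyclopentan-1-olate | C=C(C)[C@@H]1CC[C@@](C)(O[Li])[C@H]1Cc1c(OCOC)c(C)c(OCOC)c([Li])c1OCOC | intermediate
19 | dilithium salt of the hemiaminal adduct of 18 with 17 (hemiaminal carbon not defined) | C=C(C)[C@@H]1CC[C@@](C)(O[Li])[C@H]1Cc1c(OCOC)c(C)c(OCOC)c(C(O[Li])(N(C)OC)C(C)C)c1OCOC | intermediate
20 | 1-[3-{[(1S,2R,5R)-2-hydroxy-2-methyl-5-(prop-1-en-2-yl)cyclopentyl]methyl}-2,4,6-tris(methoxymethoxy)-5-methylphenyl]-2-methylpropan-1-one | C=C(C)[C@@H]1CC[C@@](C)(O)[C@H]1Cc1c(OCOC)c(C)c(OCOC)c(C(=O)C(C)C)c1OCOC | intermediate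
21 | 1-[2,4,6-trihydroxy-3-{[(1S,2R,5R)-2-hydroxy-2-methyl-5-(prop-1-en-2-yl)cyclopentyl]methyl}-5-methylphenyl]-2-methylpropan-1-one | C=C(C)[C@@H]1CC[C@@](C)(O)[C@H]1Cc1c(O)c(C)c(O)c(C(=O)C(C)C)c1O | intermediate
22 | 3-methylbut-2-en-1-yl acetate | CC(=O)OCC=C(C)C | starting material
23 | (6R)-3,5-dihydroxy-4-{[(1S,2R,5R)-2-hydroxy-2-methyl-5-(prop-1-en-2-yl)cyclopentyl]methyl}-6-methyl-6-(3-methylbut-2-en-1-yl)-2-(2-methylpropanoyl)cyclohexa-2,4-dien-1-one | C=C(C)[C@@H]1CC[C@@](C)(O)[C@H]1CC1=C(O)[C@@](C)(CC=C(C)C)C(=O)C(C(=O)C(C)C)=C1O | target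

**Step count.** Total: 11 steps. Longest linear sequence: 10 steps (1 → 23 through steps 1–5 and 7–11); the alane branch (step 6) joins at step 7.

**Steps most likely to fail**

Step 11. Facial control at the new quaternary carbon may be insufficient, since the discriminating groups sit two atoms away from the reacting carbon. Alkylation at oxygen, at the bridge-bearing ring carbon, or a second alkylation may also compete. The fallback sets out from 21 and uses the classical dearomative C-prenylation of acylphloroglucinols: prenyl bromide with aqueous KOH (or NaOMe in MeOH) at 0 °C under argon. This is expected to alkylate the methyl-bearing carbon without facial control, giving 23 together with its 6S epimer F1. The two are diastereomers because ring B is stereodefined, so preparative HPLC should separate them. The route is rejoined at 23.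

Step 7. The aluminium-bound enolate may alkylate too slowly, proton transfer between product and enolate may scramble the enolate position or cause double alkylation, and the small five-membered enone may give low enantioface selectivity. The fallback sets out from aluminium enolate 13, generated as in step 7, and splits the operation in two. The enolate is trapped with TESOTf at −78 °C to give the triethylsilyl enol ether F2, which is isolated and its enantiomeric purity checked. F2 is then cleaved with MeLi in THF at 0 °C to the regiodefined lithium enolate F3, which is benzylated with 8 in THF/DMPU at −78 °C, again anti to the isopropenyl group. The route is rejoined at 15.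

Step 10. Under Lewis-acidic conditions the tertiary carbinol of ring B may ionise or the isopropenyl group may be activated, with capture by the neighbouring phenol to give a cyclic ether; the acetal flanked by two alkyl groups may also cleave incompletely. The fallback sets out from 20 and uses silyl transfer in place of acid/thiol cleavage. TMSOTf with 2,2'-bipyridyl in MeCN at 0 °C should convert each aryl MOM ether into the aryl trimethylsilyl ether and silylate the tertiary hydroxyl, giving the tetrakis(trimethylsilyl) ether F4. Catalytic K2CO3 in MeOH at 0 °C under argon then removes all silyl groups. The route is rejoined at 21.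

**Further compounds**

F1 | step 11 | (6S)-3,5-dihydroxy-4-{[(1S,2R,5R)-2-hydroxy-2-methyl-5-(prop-1-en-2-yl)cyclopentyl]methyl}-6-methyl-6-(3-methylbut-2-en-1-yl)-2-(2-methylpropanoyl)cyclohexa-2,4-dien-1-one | C=C(C)[C@@H]1CC[C@@](C)(O)[C@H]1CC1=C(O)[C@](C)(CC=C(C)C)C(=O)C(C(=O)C(C)C)=C1O
F2 | step 7 | triethyl{[(3R)-3-(prop-1-en-2-yl)cyclopent-1-en-1-yl]oxy}silane | C=C(C)[C@@H]1CCC(O[Si](CC)(CC)CC)=C1
F3 | step 7 | lithium (3R)-3-(prop-1-en-2-yl)cyclopent-1-en-1-olate | C=C(C)[C@@H]1CCC(O[Li])=C1
F4 | step 10 | 2-methyl-1-[3-methyl-5-{[(1S,2R,5R)-2-methyl-5-(prop-1-en-2-yl)-2-(trimethylsilyloxy)cyclopentyl]methyl}-2,4,6-tris(trimethylsilyloxy)phenyl]propan-1-one | C=C(C)[C@@H]1CC[C@@](C)(O[Si](C)(C)C)[C@H]1Cc1c(O[Si](C)(C)C)c(C)c(O[Si](C)(C)C)c(C(=O)C(C)C)c1O[Si](C)(C)C
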